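Numbering: ring O1, C2–C6; side chain C1'–C15'. The route rests on the C6'–C7' disconnection, between the side-chain carbinol farthest from the ring and the first carbon of the nonyl tail. A titanium/bis(sulfonamide)-catalysed addition of dinonylzinc to a C6' aldehyde joins both fragments and sets the (6'R) carbinol in one operation. The step exploits the 1,3-anti relation of O–C6' to O–C4': in the precursor O–C2' and O–C4' are locked in a cis-1,3-dioxane, which makes C6' a β-alkoxy aldehyde, while the finished 5,6-dihydropyran-2-one ring is already in place and inert to alkylzinc. The precursor arises in four steps from propane-1,3-diol; acid then opens the dioxane.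

Key step: step 5

Assumption: the facial senses of the two catalyst-controlled steps (1 and 5) are assigned by analogy with the usual behaviour of these catalyst families; both ligands are available as either enantiomer.

Step 1
Reactants: 1 propane-1,3-diol; 2 allyl acetate
Product: 4 (4S,6S)-nona-1,8-diene-4,6-diol, via (3S)-hex-5-ene-1,3-diol 3 (not isolated)
Conditions: [Ir(cod)Cl]2 (5 mol %), (S)-Cl,MeO-BIPHEP (10 mol %), 4-chloro-3-nitrobenzoic acid (20 mol %), Cs2CO3 (40 mol %), allyl acetate (10 equiv), 1,4-dioxane, 90 °C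
Reagents that add atoms: allyl acetate (C=CCOC(C)=O)
Why: Two-directional Krische-type iridium-catalysed transfer-hydrogenative allylation from the alcohol oxidation level, in which the chiral cyclometallated π-allyliridium complex sets each carbinol centre by catalyst control and the second allylation diverts the minor enantiomer of 3 into the separable meso diol, so the C2-symmetric (4S,6S) diol should be formed in very high enantiomeric purity.

Step 2
Reactants: 4 (4S,6S)-nona-1,8-diene-4,6-diol; 5 acryloyl chloride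
Product: 6 (4S,6S)-6-hydroxynona-1,8-dien-4-yl prop-2-enoate
Conditions: acryloyl chloride (0.9 equiv, slow addition), iPr2NEt, CH2Cl2, −78 to −20 °C
Reagents that add atoms: acryloyl chloride (C=CC(=O)Cl)
Why: Mono-O-acylation of a C2-symmetric diol whose two hydroxyls are homotopic, so either one gives the same monoester, with unreacted diol recovered and recycled; no stereocenter is touched.

Step 3
Reactants: 6 (4S,6S)-6-hydroxynona-1,8-dien-4-yl prop-2-enoate; 7 (E)-but-2-enal
Product: 9 (2E,5S)-5-hydroxy-6-[(2S)-6-oxo-3,6-dihydro-2H-pyran-2-yl]hex-2-enal, via lactone alcohol 8 (not isolated)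
Conditions: second-generation Hoveyda–Grubbs catalyst [RuCl2(H2IMes)(=CH-C6H4-2-OiPr)] (5 mol %), CH2Cl2 (0.01 M), 40 °C; then (E)-but-2-enal (10 equiv), more catalyst (2 mol %), 40 °C
Reagents that add atoms: (E)-but-2-enal (C/C=C/C=O)
Why: One-pot ring-closing metathesis of the acrylate onto its neighbouring allyl group followed by cross-metathesis of the remaining type 1 terminal alkene with the type 2 enal should give the E enal, and because both the lactone and the enal are electron-poor alkenes that do not re-enter metathesis, any cycloheptene formed by closure of the two allyl termini should be reopened and drained into 9; no stereocenter is formed or touched.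

Step 4
Reactants: 9 (2E,5S)-5-hydroxy-6-[(2S)-6-oxo-3,6-dihydro-2H-pyran-2-yl]hex-2-enal; 10 acetaldehyde
Product: 12 2-[(2R,4R,6S)-2-methyl-6-{[(2S)-6-oxo-3,6-dihydro-2H-pyran-2-yl]methyl}-1,3-dioxan-4-yl]acetaldehyde, via hemiacetal 11 (not isolated)
Conditions: Bi(NO3)3·5H2O (10 mol %), MeCHO (5 equiv), CH2Cl2, rt
Reagents that add atoms: acetaldehyde (CC=O)
Why: Bismuth nitrate-mediated two-component hemiacetal formation and 6-exo-trig oxa-conjugate addition (oxa-Michael) onto the enal, reversible and therefore under thermodynamic control, so that C4' and the acetal carbon should be set from C2' in the chair with all three substituents equatorial (cis-2,4,6-dioxane, syn-1,3-diol).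

Step 5
Reactants: 12 2-[(2R,4R,6S)-2-methyl-6-{[(2S)-6-oxo-3,6-dihydro-2H-pyran-2-yl]methyl}-1,3-dioxan-4-yl]acetaldehyde; 13 nonylmagnesium bromide
Product: 15 (6S)-6-{[(2S,4S,6S)-6-[(2R)-2-hydroxyundecyl]-2-methyl-1,3-dioxan-4-yl]methyl}-5,6-dihydro-2H-pyran-2-one, via dinonylzinc 14 (not isolated)
Conditions: 13 (4.4 equiv), ZnCl2 (2.2 equiv), Et2O, 0 °C to rt; 1,4-dioxane, filter; Ti(OiPr)4 (1.2 equiv), (1S,2S)-1,2-bis(trifluoromethanesulfonamido)cyclohexane (8 mol %), toluene, −20 °C; then 12; aq. NH4Cl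
Reagents that add atoms: nonylmagnesium bromide (CCCCCCCCC[Mg]Br)
Why: Dinonylzinc passes one nonyl group to titanium, and the resulting nonyltitanium isopropoxide species delivers it to the aldehyde bound to the chiral bis(sulfonamido)titanium Lewis acid, which forms the C6'–C7' bond and the C6' carbinol in one event. The closest known reaction type is the titanium/bis(sulfonamide)-catalysed enantioselective addition of dialkylzinc reagents to aliphatic aldehydes, including β-oxygenated ones and zinc reagents made from Grignard reagents after removal of the magnesium salts with dioxane. No ring is closed. The new stereocenter C6' is set by the ligand: the (1S,2S) ligand should direct nonyl to the Re face and give the (R) carbinol, which is also the 1,3-anti product favoured by the β-oxygen at C4' of the dioxane, so ligand and substrate are matched. The step needs chemoselectivity for the aldehyde over the carbonyl and the conjugate position of the dihydropyranone; this is secured by the low reactivity of alkylzinc and alkyltitanium alkoxides towards esters and by the absence of copper, without which alkylzinc does not add in a conjugate sense.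

Step 6
Reactants: 15 (6S)-6-{[(2S,4S,6S)-6-[(2R)-2-hydroxyundecyl]-2-methyl-1,3-dioxan-4-yl]methyl}-5,6-dihydro-2H-pyran-2-one
Product: 16 (6S)-6-[(2S,4S,6R)-2,4,6-trihydroxypentadecyl]-5,6-dihydro-2H-pyran-2-one
Conditions: 2 M aq. HCl–THF (1:2), 40 °C
Reagents that add atoms: none
Why: Acid-catalysed hydrolysis of the ethylidene acetal, driven by loss of volatile acetaldehyde, should free the C2' and C4' hydroxyls without touching the conjugated lactone or any stereocenter.

Compound list
1 | propane-1,3-diol | OCCCO | starting material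
2 | allyl acetate | C=CCOC(C)=O | starting material
3 | (3S)-hex-5-ene-1,3-diol | C=CC[C@H](O)CCO | intermediate
4 | (4S,6S)-nona-1,8-diene-4,6-diol | C=CC[C@H](O)C[C@@H](O)CC=C | intermediate
5 | acryloyl chloride | C=CC(=O)Cl | starting material
6 | (4S,6S)-6-hydroxynona-1,8-dien-4-yl prop-2-enoate | C=CC[C@H](O)C[C@@H](OC(=O)C=C)CC=C | intermediate
7 | (E)-but-2-enal | C/C=C/C=O | starting material
8 | (6S)-6-[(2S)-2-hydroxypent-4-en-1-yl]-5,6-dihydro-2H-pyran-2-one | C=CC[C@H](O)C[C@@H]1CC=CC(=O)O1 | intermediate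
9 | (2E,5S)-5-hydroxy-6-[(2S)-6-oxo-3,6-dihydro-2H-pyran-2-yl]hex-2-enal | O=C/C=C/C[C@H](O)C[C@@H]1CC=CC(=O)O1 | intermediate
10 | acetaldehyde | CC=O | starting material
11 | (2E,5S)-5-(1-hydroxyethoxy)-6-[(2S)-6-oxo-3,6-dihydro-2H-pyran-2-yl]hex-2-enal (both epimers at the hemiacetal carbon) | O=C/C=C/C[C@H](OC(C)O)C[C@@H]1CC=CC(=O)O1 | intermediate
12 | 2-[(2R,4R,6S)-2-methyl-6-{[(2S)-6-oxo-3,6-dihydro-2H-pyran-2-yl]methyl}-1,3-dioxan-4-yl]acetaldehyde (all-cis dioxane) | O=CC[C@H]1C[C@@H](C[C@@H]2CC=CC(=O)O2)O[C@@H](C)O1 | intermediate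
13 | nonylmagnesium bromide | CCCCCCCCC[Mg]Br | starting material
14 | dinonylzinc | CCCCCCCCC[Zn]CCCCCCCCC | intermediate
15 | (6S)-6-{[(2S,4S,6S)-6-[(2R)-2-hydroxyundecyl]-2-methyl-1,3-dioxan-4-yl]methyl}-5,6-dihydro-2H-pyran-2-one (all-cis dioxane) | CCCCCCCCC[C@@H](O)C[C@H]1C[C@@H](C[C@@H]2CC=CC(=O)O2)O[C@@H](C)O1 | intermediate
16 | (6S)-6-[(2S,4S,6R)-2,4,6-trihydroxypentadecyl]-5,6-dihydro-2H-pyran-2-one | CCCCCCCCC[C@@H](O)C[C@H](O)C[C@H](O)C[C@@H]1CC=CC(=O)O1 | target

Total step count: 6
Longest linear sequence: 6 steps (1 → 4 → 6 → 9 → 12 → 15 → 16)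

Steps most likely to fail

Step 3. What may go wrong: the two allyl termini of 6 close on each other to a cycloheptene, or oligomerise, faster than the acrylate closes, and ring-opening does not return this material to the productive path. The fallback introduces the termini one at a time, so that ruthenium never meets a diene; it sets out from 1 and comes back at 9. Mono-silylation of 1 (NaH, TBSCl, THF) gives 3-[(tert-butyldimethylsilyl)oxy]propan-1-ol F1. The iridium-catalysed allylation of step 1 with one allyl acetate gives (3S)-1-[(tert-butyldimethylsilyl)oxy]hex-5-en-3-ol F2. Acryloylation gives (3S)-1-[(tert-butyldimethylsilyl)oxy]hex-5-en-3-yl prop-2-enoate F3. Ring-closing metathesis, now with a single terminal alkene, gives (6S)-6-{2-[(tert-butyldimethylsilyl)oxy]ethyl}-5,6-dihydro-2H-pyran-2-one F4. HF·pyridine gives (6S)-6-(2-hydroxyethyl)-5,6-dihydro-2H-pyran-2-one F5, and Dess–Martin periodinane gives [(2S)-6-oxo-3,6-dihydro-2H-pyran-2-yl]acetaldehyde F6. Brown-type allylboration with (−)-B-allyldiisopinocampheylborane (Et2O, −78 °C, ethanolamine work-up; reagent control) gives 8, now isolated, and cross-metathesis of 8 with 7 gives 9.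

Step 4. What may go wrong: the free C2' hydroxyl adds to ring carbon C4 of the dihydropyranone (bridged bicyclic lactone), or the enal is consumed by self-condensation before the hemiacetal closes. The fallback sets C4' by a second reagent-controlled allylation and carries the oxygens as silyl ethers; it sets out from 8 (isolated by stopping step 3 before the enal is added) and comes back at 16. TBSOTf/2,6-lutidine gives (6S)-6-[(2S)-2-[(tert-butyldimethylsilyl)oxy]pent-4-en-1-yl]-5,6-dihydro-2H-pyran-2-one F7. Ozonolysis of the terminal alkene (O3, CH2Cl2, −78 °C, indicator; PPh3) gives (3R)-3-[(tert-butyldimethylsilyl)oxy]-4-[(2S)-6-oxo-3,6-dihydro-2H-pyran-2-yl]butanal F8. Allylboration with (−)-B-allyldiisopinocampheylborane should give the 1,3-syn alcohol (6S)-6-[(2S,4S)-2-[(tert-butyldimethylsilyl)oxy]-4-hydroxyhept-6-en-1-yl]-5,6-dihydro-2H-pyran-2-one F9. Silylation gives (6S)-6-[(2R,4S)-2,4-bis[(tert-butyldimethylsilyl)oxy]hept-6-en-1-yl]-5,6-dihydro-2H-pyran-2-one F10, and a second ozonolysis gives (3R,5R)-3,5-bis[(tert-butyldimethylsilyl)oxy]-6-[(2S)-6-oxo-3,6-dihydro-2H-pyran-2-yl]hexanal F11. The zinc addition of step 5 (14, Ti(OiPr)4, same ligand) gives (6S)-6-[(2R,4S,6R)-2,4-bis[(tert-butyldimethylsilyl)oxy]-6-hydroxypentadecyl]-5,6-dihydro-2H-pyran-2-one F12, and aqueous HF in MeCN gives 16.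

Step 5. What may go wrong: insufficient facial selectivity at C6', through an uncatalysed background addition or interference of the dioxane oxygens with the chiral titanium complex. The fallback makes the C6'–C7' bond without stereocontrol and sets the configuration afterwards by hydroxyl-directed reduction; it sets out from 12 and comes back at 16. Ligand-free addition of 14 with Ti(OiPr)4 gives (6S)-6-{[(2S,4S,6S)-6-(2-hydroxyundecyl)-2-methyl-1,3-dioxan-4-yl]methyl}-5,6-dihydro-2H-pyran-2-one as both carbinol epimers F13. Dess–Martin periodinane gives the ketone (6S)-6-{[(2R,4S,6R)-2-methyl-6-(2-oxoundecyl)-1,3-dioxan-4-yl]methyl}-5,6-dihydro-2H-pyran-2-one F14. Aqueous HCl in THF removes the acetal to give (6S)-6-[(2S,4R)-2,4-dihydroxy-6-oxopentadecyl]-5,6-dihydro-2H-pyran-2-one F15. Evans–Saksena reduction (Me4NBH(OAc)3, MeCN/AcOH, −30 °C), with intramolecular hydride delivery from the C4' oxygen, should set C6' anti to C4' and give 16.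

Further compounds
F1 | step 3 | 3-[(tert-butyldimethylsilyl)oxy]propan-1-ol | CC(C)(C)[Si](C)(C)OCCCO
F2 | step 3 | (3S)-1-[(tert-butyldimethylsilyl)oxy]hex-5-en-3-ol | CC(C)(C)[Si](C)(C)OCC[C@@H](O)CC=C
F3 | step 3 | (3S)-1-[(tert-butyldimethylsilyl)oxy]hex-5-en-3-yl prop-2-enoate | CC(C)(C)[Si](C)(C)OCC[C@@H](OC(=O)C=C)CC=C
F4 | step 3 | (6S)-6-{2-[(tert-butyldimethylsilyl)oxy]ethyl}-5,6-dihydro-2H-pyran-2-one | CC(C)(C)[Si](C)(C)OCC[C@@H]1CC=CC(=O)O1
F5 | step 3 | (6S)-6-(2-hydroxyethyl)-5,6-dihydro-2H-pyran-2-one | OCC[C@@H]1CC=CC(=O)O1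
F6 | step 3 | [(2S)-6-oxo-3,6-dihydro-2H-pyran-2-yl]acetaldehyde | O=CC[C@@H]1CC=CC(=O)O1
F7 | step 4 | (6S)-6-[(2S)-2-[(tert-butyldimethylsilyl)oxy]pent-4-en-1-yl]-5,6-dihydro-2H-pyran-2-one | C=CC[C@H](O[Si](C)(C)C(C)(C)C)C[C@@H]1CC=CC(=O)O1
F8 | step 4 | (3R)-3-[(tert-butyldimethylsilyl)oxy]-4-[(2S)-6-oxo-3,6-dihydro-2H-pyran-2-yl]butanal | O=CC[C@H](O[Si](C)(C)C(C)(C)C)C[C@@H]1CC=CC(=O)O1
F9 | step 4 | (6S)-6-[(2S,4S)-2-[(tert-butyldimethylsilyl)oxy]-4-hydroxyhept-6-en-1-yl]-5,6-dihydro-2H-pyran-2-one | C=CC[C@H](O)C[C@H](O[Si](C)(C)C(C)(C)C)C[C@@H]1CC=CC(=O)O1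
F10 | step 4 | (6S)-6-[(2R,4S)-2,4-bis[(tert-butyldimethylsilyl)oxy]hept-6-en-1-yl]-5,6-dihydro-2H-pyran-2-one | C=CC[C@H](O[Si](C)(C)C(C)(C)C)C[C@H](O[Si](C)(C)C(C)(C)C)C[C@@H]1CC=CC(=O)O1
F11 | step 4 | (3R,5R)-3,5-bis[(tert-butyldimethylsilyl)oxy]-6-[(2S)-6-oxo-3,6-dihydro-2H-pyran-2-yl]hexanal | O=CC[C@H](O[Si](C)(C)C(C)(C)C)C[C@H](O[Si](C)(C)C(C)(C)C)C[C@@H]1CC=CC(=O)O1
F12 | step 4 | (6S)-6-[(2R,4S,6R)-2,4-bis[(tert-butyldimethylsilyl)oxy]-6-hydroxypentadecyl]-5,6-dihydro-2H-pyran-2-one | CCCCCCCCC[C@@H](O)C[C@H](O[Si](C)(C)C(C)(C)C)C[C@H](O[Si](C)(C)C(C)(C)C)C[C@@H]1CC=CC(=O)O1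
F13 | step 5 | (6S)-6-{[(2S,4S,6S)-6-(2-hydroxyundecyl)-2-methyl-1,3-dioxan-4-yl]methyl}-5,6-dihydro-2H-pyran-2-one, both epimers at the carbinol carbon | CCCCCCCCCC(O)C[C@H]1C[C@@H](C[C@@H]2CC=CC(=O)O2)O[C@@H](C)O1
F14 | step 5 | (6S)-6-{[(2R,4S,6R)-2-methyl-6-(2-oxoundecyl)-1,3-dioxan-4-yl]methyl}-5,6-dihydro-2H-pyran-2-one | CCCCCCCCCC(=O)C[C@H]1C[C@@H](C[C@@H]2CC=CC(=O)O2)O[C@@H](C)O1
F15 | step 5 | (6S)-6-[(2S,4R)-2,4-dihydroxy-6-oxopentadecyl]-5,6-dihydro-2H-pyran-2-one | CCCCCCCCCC(=O)C[C@H](O)C[C@H](O)C[C@@H]1CC=CC(=O)O1
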